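**Retrosynthetic overview** (eremophilane numbering: ring A = C1, C2, C3, C4, C5, C10; ring B = C5, C6, C7, C8, C9, C10)

- The C3 ester is made last (Yamaguchi) from the trienoic acid, itself built by carboalumination and cross-coupling. Before that, the 9α-hydroxyl comes from a Rubottom oxidation and the C7 isopropylidene from an acetone aldol and dehydration on a trans-decal-8-one.
- The trans-decalone comes from a Δ9(10)-3,8-enedione by one dissolving-metal reduction (C10 trans, C3 equatorial OH). The C8 carbonyl comes from allylic oxidation of the C9=C10 alkene.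
- Ring A is closed by a bridged, boat-only Claisen rearrangement of an (E)-2-ethylidenepyran fused to ring B: C4–C5 forms while O–C9 breaks. The oxygen that starts on C9 ends as the C3 carbonyl, and the C9 carbinol chirality (from a CBS reduction) is relayed to C5 and, through the enol ether geometry, to C4.
- Enabling feature: the atoms O–C3–C4···C5–C10–C9 form a 1,5-related array across the ring fusion, and C3 is already tied to C10 through C2–C1. A pyran made by 6-exo hydroalkoxylation of an alkynyl cyclohexenol therefore holds all of ring A as a [3,3] retron, and C9 is the carbon that is re-oxygenated later.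
- Ring order: ring B is bought (3-methylcyclohex-2-enone); a temporary pyran is made in step 5 and opened in step 6, which closes ring A, the last ring of the skeleton.

Key step: step 6

Remark on numbering: the target is 3R,4R,5R,9S,10R, that is 3α-acyloxy, 4β,5β-dimethyl, 9α-hydroxy, 10α-H on a trans-decalin; the SMILES in the compound list are authoritative for configuration.
Assumption: the (S)-oxazaborolidine is taken to give the R carbinol in step 4 (the fully substituted enone carbon acting as the large group); if the opposite sense is found, the R catalyst is used.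
Assumption: 3-methylcyclohex-2-en-1-one, pent-3-yn-1-ol, (E)-oct-2-enal and ethyl (E)-3-iodoprop-2-enoate are bought.

**Route**

Step 1
Reactants: 1 3-methylcyclohex-2-en-1-one
Product: 2 2-iodo-3-methylcyclohex-2-en-1-one
Conditions: I2, pyridine/CH2Cl2, 0 °C → rt
Reagents that add atoms: iodine [I][I]
Why: Pyridine-mediated α-iodination of the enone (conjugate addition of pyridine, iodination of the enolate, elimination) puts the coupling handle on C10, and no stereocenter is formed.

Step 2
Reactants: 3 pent-3-yn-1-ol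
Product: 4 5-iodopent-2-yne
Conditions: I2, PPh3, imidazole, CH2Cl2, 0 °C
Reagents that add atoms: iodine [I][I]
Why: Appel-type iodination displaces the alkoxyphosphonium group by iodide in an SN2 step at the primary carbon and leaves the internal alkyne untouched.

Step 3
Reactants: 2 2-iodo-3-methylcyclohex-2-en-1-one; 4 5-iodopent-2-yne
Product: 6 3-methyl-2-(pent-3-yn-1-yl)cyclohex-2-en-1-one, via pent-3-yn-1-ylzinc iodide 5 (not isolated)
Conditions: 4, Zn dust, LiCl, THF, 40 °C; then 2, Pd(OAc)2 (2 mol %), SPhos (4 mol %), THF, rt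
Reagents that add atoms: none
Why: Zinc insertion into the primary iodide gives an alkylzinc that tolerates the ketone and couples with the α-iodoenone in a Negishi sp3–sp2 cross-coupling, which attaches C1–C4 and the C4 methyl to C10.

Step 4
Reactants: 6 3-methyl-2-(pent-3-yn-1-yl)cyclohex-2-en-1-one
Product: 7 (1R)-3-methyl-2-(pent-3-yn-1-yl)cyclohex-2-en-1-ol
Conditions: (S)-2-methyl-CBS-oxazaborolidine (20 mol %), catecholborane, toluene, −78 °C; aq NaOH work-up
Reagents that add atoms: none
Why: Corey–Bakshi–Shibata reduction delivers hydride to one face of the ketone with the fully substituted alkene carbon as the large group, which sets C9 as R (the only external source of chirality in the route), and catecholborane at low temperature does not hydroborate the alkyne.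

Step 5
Reactants: 7 (1R)-3-methyl-2-(pent-3-yn-1-yl)cyclohex-2-en-1-ol
Product: 8 (2E,8aR)-2-ethylidene-5-methyl-3,4,6,7,8,8a-hexahydro-2H-chromene
Conditions: La[N(SiMe3)2]3 (5 mol %), toluene, 100 °C; filtration through Et3N-treated basic alumina
Reagents that add atoms: none
Why: Lanthanide-amide-catalysed intramolecular hydroalkoxylation of an alkynyl alcohol inserts the alkyne syn into the La–O bond in the 6-exo mode and protonolysis retains the geometry, so O and the new H end cis and the methyl trans to oxygen (E), while acid-free handling keeps the exocyclic enol ether from drifting into the ring.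

Step 6
Reactants: 8 (2E,8aR)-2-ethylidene-5-methyl-3,4,6,7,8,8a-hexahydro-2H-chromene
Product: 9 (1R,8aR)-1,8a-dimethyl-3,4,6,7,8,8a-hexahydronaphthalen-2(1H)-one
Conditions: toluene (0.05 M), 2,6-di-tert-butyl-4-methylpyridine (5 mol %), 200 °C, sealed base-washed tube
Reagents that add atoms: none
Why: Proposed new method: a thermal [3,3] shift (Claisen rearrangement) of the allyl vinyl ether C4=C3–O–C9–C10=C5 in which C3 and C10 are bridged by C2–C1, so the only transition state is a boat shaped like bicyclo[2.2.2]octane, with O–C9 breaking while C4–C5 forms and the new C3 carbonyl driving the step; the closest known reactions are the carbocyclising Claisen rearrangements of 2-alkenyl-dihydropyrans and of 2-methylene-6-vinyltetrahydropyrans and the boat Cope rearrangement of 1,4-dimethylenecyclohexane. Ring A (C3, C4, C5, C10, C1, C2) is closed in a pericyclic suprafacial mode by the C4–C5 bond between the two exocyclic alkene carbons of the pyran, which is opened in the same event. C5 is set by transfer of chirality from C9, because C4 must arrive on the face of the ring B allyl unit that carried the oxygen, which leaves the C5 methyl on the opposite β face. C4 is set by the enol ether geometry, because in the boat the substituent trans to oxygen eclipses the C5 methyl and becomes the 4β (4R) methyl cis to it. The step needs the concerted shift to win over ionisation of the allylic C9–O bond and over acid-promoted migration of the enol ether double bond into the pyran ring, and a non-polar solvent, base-washed glass and a hindered pyridine should secure this, while no other 1,5-diene is present.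

Step 7
Reactants: 9 (1R,8aR)-1,8a-dimethyl-3,4,6,7,8,8a-hexahydronaphthalen-2(1H)-one
Product: 10 (1R,8aR)-1,8a-dimethyl-3,4,8,8a-tetrahydronaphthalene-2,6(1H,7H)-dione
Conditions: Rh2(cap)4 (dirhodium tetracaprolactamate, 1 mol %), 70% aq t-BuOOH, 1,2-dichloroethane, 40 °C
Reagents that add atoms: tert-butyl hydroperoxide CC(C)(C)OO
Why: Radical allylic oxidation, in which the tert-butylperoxyl radical abstracts the C8 hydrogen to give the allyl radical with a tertiary terminus at C10 (the selectivity known from Δ5-steroids to 7-ketones), gives the C8 enone, and the base-free conditions keep C4 from epimerising.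

Step 8
Reactants: 10 (1R,8aR)-1,8a-dimethyl-3,4,8,8a-tetrahydronaphthalene-2,6(1H,7H)-dione
Product: 11 (4aS,5R,6R,8aS)-6-hydroxy-4a,5-dimethyloctahydronaphthalen-2(1H)-one
Conditions: Li, NH3(l)/THF, t-BuOH (3 equiv), −78 → −33 °C; isoprene; then NH4Cl
Reagents that add atoms: none
Why: In this dissolving-metal reduction the enone is reduced first and its β-carbon C10 is protonated axially to give the trans ring fusion (10α-H) while C8 stays masked as the lithium enolate, and the C3 ketone is reduced under thermodynamic control to the equatorial 3α-alcohol trans to the equatorial 4β-methyl.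

Step 9
Reactants: 11 (4aS,5R,6R,8aS)-6-hydroxy-4a,5-dimethyloctahydronaphthalen-2(1H)-one
Product: 12 (4aS,5R,6R,8aS)-4a,5-dimethyl-6-[(triethylsilyl)oxy]octahydronaphthalen-2(1H)-one
Conditions: Et3SiCl, imidazole, CH2Cl2, 0 °C
Reagents that add atoms: chlorotriethylsilane CC[Si](Cl)(CC)CC
Why: Silylation of the secondary alcohol protects O3 through the enolate chemistry with a group that can later be removed beside a tert-butyldimethylsilyl ether.

Step 10
Reactants: 12 (4aS,5R,6R,8aS)-4a,5-dimethyl-6-[(triethylsilyl)oxy]octahydronaphthalen-2(1H)-one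
Product: 13 (3S,4aS,5R,6R,8aS)-3-(2-hydroxypropan-2-yl)-4a,5-dimethyl-6-[(triethylsilyl)oxy]octahydronaphthalen-2(1H)-one
Conditions: LiN(i-Pr)2, THF, −78 °C; ZnCl2; acetone, −78 → −40 °C; aq NH4Cl
Reagents that add atoms: acetone CC(C)=O
Why: Kinetic deprotonation of the trans-decal-8-one goes to C7, away from the ring fusion as in 5α-3-keto steroids, and the zinc enolate adds to acetone in an aldol reaction, the new C7 center (expected equatorial) being removed in the next step.

Step 11
Reactants: 13 (3S,4aS,5R,6R,8aS)-3-(2-hydroxypropan-2-yl)-4a,5-dimethyl-6-[(triethylsilyl)oxy]octahydronaphthalen-2(1H)-one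
Product: 15 (4aS,5R,6R,8aS)-4a,5-dimethyl-3-(propan-2-ylidene)-6-[(triethylsilyl)oxy]octahydronaphthalen-2(1H)-one, via tertiary methanesulfonate 14 (not isolated)
Conditions: MsCl, Et3N, DMAP (5 mol %), CH2Cl2, 0 °C; then DBU, rt
Reagents that add atoms: none
Why: Mesylation and E1cB elimination of the β-sulfonyloxy ketone give the enone, and DBU equilibrates any isopropenyl isomer into the conjugated isopropylidene ketone.

Step 12
Reactants: 15 (4aS,5R,6R,8aS)-4a,5-dimethyl-3-(propan-2-ylidene)-6-[(triethylsilyl)oxy]octahydronaphthalen-2(1H)-one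
Product: 17 (1S,4aR,5R,6R,8aR)-1-[(tert-butyldimethylsilyl)oxy]-4a,5-dimethyl-3-(propan-2-ylidene)-6-[(triethylsilyl)oxy]octahydronaphthalen-2(1H)-one, via silyl dienol ether 16 (not isolated)
Conditions: LiN(i-Pr)2, THF, −78 °C; TBSOTf; then mCPBA, NaHCO3, CH2Cl2, −20 → 0 °C
Reagents that add atoms: tert-butyldimethylsilyl trifluoromethanesulfonate CC(C)(C)[Si](C)(C)OS(=O)(=O)C(F)(F)F; 3-chloroperbenzoic acid OOC(=O)c1cccc(Cl)c1
Why: In this Rubottom oxidation of a 2-silyloxy-1,3-diene the base removes the only α′ hydrogen (C9) kinetically, the electron-rich C8=C9 bond is epoxidised from the α face because the β face is shielded by the axial C5 methyl in a 1,3 relation, and silyl migration gives the equatorial 9α-silyloxy ketone.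

Step 13
Reactants: 17 (1S,4aR,5R,6R,8aR)-1-[(tert-butyldimethylsilyl)oxy]-4a,5-dimethyl-3-(propan-2-ylidene)-6-[(triethylsilyl)oxy]octahydronaphthalen-2(1H)-one
Product: 18 (1S,4aR,5R,6R,8aR)-1-[(tert-butyldimethylsilyl)oxy]-6-hydroxy-4a,5-dimethyl-3-(propan-2-ylidene)octahydronaphthalen-2(1H)-one
Conditions: PPTS (10 mol %), MeOH/CH2Cl2, 0 °C
Reagents that add atoms: none
Why: Acid-catalysed methanolysis cleaves the triethylsilyl ether much faster than the tert-butyldimethylsilyl ether, which frees O3 only.

Step 14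
Reactants: 19 (E)-oct-2-enal
Product: 20 (E)-non-3-en-1-yne
Conditions: Me3SiCHN2, LiN(i-Pr)2, THF, −78 °C → rt
Reagents that add atoms: (trimethylsilyl)diazomethane C[Si](C)(C)C=[N+]=[N-]
Why: In this Colvin homologation the lithiated silyldiazomethane adds to the aldehyde, Peterson elimination gives a diazoalkene, and loss of N2 with a 1,2-hydride shift of the alkylidene carbene gives the terminal alkyne with the E alkene untouched.

Step 15
Reactants: 20 (E)-non-3-en-1-yne; 21 ethyl (E)-3-iodoprop-2-enoate
Product: 23 ethyl (2E,4E,6E)-5-methyldodeca-2,4,6-trienoate, via alkenylalane 22 (not isolated)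
Conditions: Me3Al, Cp2ZrCl2 (20 mol %), CH2Cl2, 0 °C → rt; then 21, Pd(PPh3)4 (5 mol %), ZnCl2, THF, rt
Reagents that add atoms: trimethylaluminium C[Al](C)C
Why: Zirconium-catalysed methylalumination adds methyl and aluminium syn across the terminal alkyne with methyl on the inner carbon, and Negishi cross-coupling of the alkenylalane with the E iodoacrylate proceeds with retention at both partners, which fixes the 4E and 2E double bonds.

Step 16
Reactants: 23 ethyl (2E,4E,6E)-5-methyldodeca-2,4,6-trienoate
Product: 24 (2E,4E,6E)-5-methyldodeca-2,4,6-trienoic acid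
Conditions: LiOH, THF/MeOH/H2O, rt; then 1 M HCl
Reagents that add atoms: lithium hydroxide [Li+].[OH-]
Why: Saponification of the ethyl ester at room temperature is mild enough not to isomerise the triene.

Step 17
Reactants: 18 (1S,4aR,5R,6R,8aR)-1-[(tert-butyldimethylsilyl)oxy]-6-hydroxy-4a,5-dimethyl-3-(propan-2-ylidene)octahydronaphthalen-2(1H)-one; 24 (2E,4E,6E)-5-methyldodeca-2,4,6-trienoic acid
Product: 26 (1R,2R,4aR,5S,8aR)-5-[(tert-butyldimethylsilyl)oxy]-1,8a-dimethyl-6-oxo-7-(propan-2-ylidene)decahydronaphthalen-2-yl (2E,4E,6E)-5-methyldodeca-2,4,6-trienoate, via mixed anhydride 25 (not isolated)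
Conditions: 24, 2,4,6-trichlorobenzoyl chloride, Et3N, THF, rt; then 18, DMAP, toluene, rt → 40 °C
Reagents that add atoms: none
Why: In this Yamaguchi esterification DMAP attacks the mixed anhydride at the less hindered trienoyl carbonyl and the acylpyridinium ion acylates the hindered equatorial C3 alcohol with retention at C3, while O9 is blocked as its silyl ether.

Step 18
Reactants: 26 (1R,2R,4aR,5S,8aR)-5-[(tert-butyldimethylsilyl)oxy]-1,8a-dimethyl-6-oxo-7-(propan-2-ylidene)decahydronaphthalen-2-yl (2E,4E,6E)-5-methyldodeca-2,4,6-trienoate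
Product: 27 (1R,2R,4aR,5S,8aR)-5-hydroxy-1,8a-dimethyl-6-oxo-7-(propan-2-ylidene)decahydronaphthalen-2-yl (2E,4E,6E)-5-methyldodeca-2,4,6-trienoate (CNP0211657.1)
Conditions: HF·pyridine, pyridine/THF, 0 °C → rt
Reagents that add atoms: none
Why: Fluoride cleavage of the silyl ether under buffered, non-basic conditions frees the 9α-hydroxyl without epimerising the α-ketol or cleaving the ester.

**Compound list**

1 | 3-methylcyclohex-2-en-1-one | CC1=CC(=O)CCC1 | starting material
2 | 2-iodo-3-methylcyclohex-2-en-1-one | CC1=C(I)C(=O)CCC1 | intermediate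
3 | pent-3-yn-1-ol | CC#CCCO | starting material
4 | 5-iodopent-2-yne | CC#CCCI | intermediate
5 | pent-3-yn-1-ylzinc iodide | CC#CCC[Zn]I | intermediate
6 | 3-methyl-2-(pent-3-yn-1-yl)cyclohex-2-en-1-one | CC#CCCC1=C(C)CCCC1=O | intermediate
7 | (1R)-3-methyl-2-(pent-3-yn-1-yl)cyclohex-2-en-1-ol | CC#CCCC1=C(C)CCC[C@H]1O | intermediate
8 | (2E,8aR)-2-ethylidene-5-methyl-3,4,6,7,8,8a-hexahydro-2H-chromene | C/C=C1\CCC2=C(C)CCC[C@H]2O1 | intermediate
9 | (1R,8aR)-1,8a-dimethyl-3,4,6,7,8,8a-hexahydronaphthalen-2(1H)-one | O=C1CCC2=CCCC[C@]2(C)[C@H]1C | intermediate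
10 | (1R,8aR)-1,8a-dimethyl-3,4,8,8a-tetrahydronaphthalene-2,6(1H,7H)-dione | O=C1CCC2=CC(=O)CC[C@]2(C)[C@H]1C | intermediate
11 | (4aS,5R,6R,8aS)-6-hydroxy-4a,5-dimethyloctahydronaphthalen-2(1H)-one | O[C@@H]1CC[C@H]2CC(=O)CC[C@]2(C)[C@H]1C | intermediate
12 | (4aS,5R,6R,8aS)-4a,5-dimethyl-6-[(triethylsilyl)oxy]octahydronaphthalen-2(1H)-one | CC[Si](CC)(CC)O[C@@H]1CC[C@H]2CC(=O)CC[C@]2(C)[C@H]1C | intermediate
13 | (3S,4aS,5R,6R,8aS)-3-(2-hydroxypropan-2-yl)-4a,5-dimethyl-6-[(triethylsilyl)oxy]octahydronaphthalen-2(1H)-one | CC[Si](CC)(CC)O[C@@H]1CC[C@H]2CC(=O)[C@H](C(C)(C)O)C[C@]2(C)[C@H]1C | intermediate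
14 | tertiary methanesulfonate of 13 (OMs in place of the side-chain OH) | CC[Si](CC)(CC)O[C@@H]1CC[C@H]2CC(=O)[C@H](C(C)(C)OS(C)(=O)=O)C[C@]2(C)[C@H]1C | intermediate
15 | (4aS,5R,6R,8aS)-4a,5-dimethyl-3-(propan-2-ylidene)-6-[(triethylsilyl)oxy]octahydronaphthalen-2(1H)-one | CC[Si](CC)(CC)O[C@@H]1CC[C@H]2CC(=O)C(=C(C)C)C[C@]2(C)[C@H]1C | intermediate
16 | tert-butyldimethylsilyl dienol ether of 15 (C8 silyloxy, C8=C9 alkene, C7 isopropylidene) | CC[Si](CC)(CC)O[C@@H]1CC[C@H]2C=C(O[Si](C)(C)C(C)(C)C)C(=C(C)C)C[C@]2(C)[C@H]1C | intermediate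
17 | (1S,4aR,5R,6R,8aR)-1-[(tert-butyldimethylsilyl)oxy]-4a,5-dimethyl-3-(propan-2-ylidene)-6-[(triethylsilyl)oxy]octahydronaphthalen-2(1H)-one | CC[Si](CC)(CC)O[C@@H]1CC[C@H]2[C@H](O[Si](C)(C)C(C)(C)C)C(=O)C(=C(C)C)C[C@]2(C)[C@H]1C | intermediate
18 | (1S,4aR,5R,6R,8aR)-1-[(tert-butyldimethylsilyl)oxy]-6-hydroxy-4a,5-dimethyl-3-(propan-2-ylidene)octahydronaphthalen-2(1H)-one | O[C@@H]1CC[C@H]2[C@H](O[Si](C)(C)C(C)(C)C)C(=O)C(=C(C)C)C[C@]2(C)[C@H]1C | intermediate
19 | (E)-oct-2-enal | CCCCC/C=C/C=O | starting material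
20 | (E)-non-3-en-1-yne | CCCCC/C=C/C#C | intermediate
21 | ethyl (E)-3-iodoprop-2-enoate | CCOC(=O)/C=C/I | starting material
22 | dimethyl[(1E,3E)-2-methylnona-1,3-dien-1-yl]alane | CCCCC/C=C/C(C)=C/[Al](C)C | intermediate
23 | ethyl (2E,4E,6E)-5-methyldodeca-2,4,6-trienoate | CCCCC/C=C/C(C)=C/C=C/C(=O)OCC | intermediate
24 | (2E,4E,6E)-5-methyldodeca-2,4,6-trienoic acid | CCCCC/C=C/C(C)=C/C=C/C(=O)O | intermediate
25 | (2E,4E,6E)-5-methyldodeca-2,4,6-trienoic 2,4,6-trichlorobenzoic anhydride | CCCCC/C=C/C(C)=C/C=C/C(=O)OC(=O)c1c(Cl)cc(Cl)cc1Cl | intermediate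
26 | (1R,2R,4aR,5S,8aR)-5-[(tert-butyldimethylsilyl)oxy]-1,8a-dimethyl-6-oxo-7-(propan-2-ylidene)decahydronaphthalen-2-yl (2E,4E,6E)-5-methyldodeca-2,4,6-trienoate | CCCCC/C=C/C(C)=C/C=C/C(=O)O[C@@H]1CC[C@H]2[C@H](O[Si](C)(C)C(C)(C)C)C(=O)C(=C(C)C)C[C@]2(C)[C@H]1C | intermediate
27 | (1R,2R,4aR,5S,8aR)-5-hydroxy-1,8a-dimethyl-6-oxo-7-(propan-2-ylidene)decahydronaphthalen-2-yl (2E,4E,6E)-5-methyldodeca-2,4,6-trienoate | CCCCC/C=C/C(C)=C/C=C/C(=O)O[C@@H]1CC[C@H]2[C@H](O)C(=O)C(=C(C)C)C[C@]2(C)[C@H]1C | target

**Step count and risks**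

Total step count: 18. Longest linear sequence: 14 steps (1, 3 to 13, 17, 18).

Steps most likely to fail:

1. Step 6 (proposed new method). The boat transition state, with two methyl groups eclipsed across the forming bond, may lie so high that heterolysis of the allylic C9–O bond overtakes the concerted shift. That would cause loss of chirality transfer, 1,3-recombination or elimination to a diene. Migration of the enol ether double bond into the pyran ring would stop the rearrangement altogether.
 Fallback (known chemistry only; intermolecular [3,3] shift, then Dieckmann closure of ring A; sets out from 2 and returns at 9):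
 - Negishi coupling of 2 with (3-tert-butoxy-3-oxopropyl)zinc bromide under the conditions of step 3 should give tert-butyl 3-(2-methyl-6-oxocyclohex-1-en-1-yl)propanoate F1.
 - Corey–Bakshi–Shibata reduction as in step 4 should give tert-butyl 3-[(6R)-6-hydroxy-2-methylcyclohex-1-en-1-yl]propanoate F2.
 - Johnson–Claisen rearrangement with triethyl orthopropionate (propionic acid catalyst, xylene, 140 °C) should form the C4–C5 bond through a chair transition state with the same C9-to-C5 chirality transfer. It should give ethyl (2R)-2-[(1R)-2-(3-tert-butoxy-3-oxopropyl)-1-methylcyclohex-2-en-1-yl]propanoate F3 together with its C4 epimer.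
 - Dieckmann condensation (KOt-Bu, THF) closes ring A by the C2–C3 bond to tert-butyl (1R,8aR)-1,8a-dimethyl-2-oxo-1,2,3,4,6,7,8,8a-octahydronaphthalene-3-carboxylate F4.
 - CF3CO2H in CH2Cl2, then warming in toluene, removes the tert-butyl group and CO2 and leads to 9; the C4 epimer is removed by chromatography.

2. Step 5. Insertion of the internal alkyne into the La–O bond of a hindered secondary allylic alkoxide may be slow. Erosion of the E geometry, or base- or acid-promoted drift of the double bond into the pyran ring, would then show up as the C4 epimer (or as no reaction) in step 6.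
 Fallback (anti-iodoalkoxylation of a terminal alkyne, then methylation with retention; sets out from 2 and returns at 8):
 - Negishi coupling of 2 with [4-(trimethylsilyl)but-3-yn-1-yl]zinc iodide should give 3-methyl-2-[4-(trimethylsilyl)but-3-yn-1-yl]cyclohex-2-en-1-one F5.
 - Corey–Bakshi–Shibata reduction as in step 4 should give (1R)-3-methyl-2-[4-(trimethylsilyl)but-3-yn-1-yl]cyclohex-2-en-1-ol F6.
 - K2CO3 in methanol removes the silyl group to give (1R)-2-(but-3-yn-1-yl)-3-methylcyclohex-2-en-1-ol F7.
 - Bis(pyridine)iodonium tetrafluoroborate in CH2Cl2 at −40 °C should add oxygen and iodine anti across the alkyne in the 6-exo mode, giving (2E,8aR)-2-(iodomethylidene)-5-methyl-3,4,6,7,8,8a-hexahydro-2H-chromene F8 with iodine trans to oxygen.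
 - Negishi coupling with MeZnCl and Pd(PPh3)4 replaces iodine by methyl with retention and gives 8.

3. Step 8. Protonation of the C8 enolate while lithium is still present would over-reduce C8 to the alcohol; enolisation of the C3 ketone would leave it unreduced; pinacol coupling of the ketyl is a further loss channel.
 Fallback (the two reductions are separated; sets out from 9 and returns at 12):
 - Li in NH3 with t-BuOH reduces only the isolated C3 ketone of 9 (the trisubstituted alkene is inert) to the equatorial alcohol (1R,2R,8aR)-1,8a-dimethyl-1,2,3,4,6,7,8,8a-octahydronaphthalen-2-ol F9.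
 - Et3SiCl and imidazole give triethyl{[(1R,2R,8aR)-1,8a-dimethyl-1,2,3,4,6,7,8,8a-octahydronaphthalen-2-yl]oxy}silane F10.
 - Allylic oxidation as in step 7 gives (4aR,5R,6R)-4a,5-dimethyl-6-[(triethylsilyl)oxy]-4,4a,5,6,7,8-hexahydronaphthalen-2(3H)-one F11.
 - Li in NH3 with one equivalent of t-BuOH then reduces only the enone to the trans-fused ketone 12.

Further compounds
F1 | step 6 | tert-butyl 3-(2-methyl-6-oxocyclohex-1-en-1-yl)propanoate | CC1=C(CCC(=O)OC(C)(C)C)C(=O)CCC1
F2 | step 6 | tert-butyl 3-[(6R)-6-hydroxy-2-methylcyclohex-1-en-1-yl]propanoate | CC(C)(C)OC(=O)CCC1=C(C)CCC[C@H]1O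
F3 | step 6 | ethyl (2R)-2-[(1R)-2-(3-tert-butoxy-3-oxopropyl)-1-methylcyclohex-2-en-1-yl]propanoate | CCOC(=O)[C@H](C)[C@@]1(C)CCCC=C1CCC(=O)OC(C)(C)C
F4 | step 6 | tert-butyl (1R,8aR)-1,8a-dimethyl-2-oxo-1,2,3,4,6,7,8,8a-octahydronaphthalene-3-carboxylate (C3 enolisable, not specified) | O=C1C(C(=O)OC(C)(C)C)CC2=CCCC[C@]2(C)[C@H]1C
F5 | step 5 | 3-methyl-2-[4-(trimethylsilyl)but-3-yn-1-yl]cyclohex-2-en-1-one | C[Si](C)(C)C#CCCC1=C(C)CCCC1=O
F6 | step 5 | (1R)-3-methyl-2-[4-(trimethylsilyl)but-3-yn-1-yl]cyclohex-2-en-1-ol | C[Si](C)(C)C#CCCC1=C(C)CCC[C@H]1O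
F7 | step 5 | (1R)-2-(but-3-yn-1-yl)-3-methylcyclohex-2-en-1-ol | C#CCCC1=C(C)CCC[C@H]1O
F8 | step 5 | (2E,8aR)-2-(iodomethylidene)-5-methyl-3,4,6,7,8,8a-hexahydro-2H-chromene | I/C=C1\CCC2=C(C)CCC[C@H]2O1
F9 | step 8 | (1R,2R,8aR)-1,8a-dimethyl-1,2,3,4,6,7,8,8a-octahydronaphthalen-2-ol | O[C@@H]1CCC2=CCCC[C@]2(C)[C@H]1C
F10 | step 8 | triethyl{[(1R,2R,8aR)-1,8a-dimethyl-1,2,3,4,6,7,8,8a-octahydronaphthalen-2-yl]oxy}silane | CC[Si](CC)(CC)O[C@@H]1CCC2=CCCC[C@]2(C)[C@H]1C
F11 | step 8 | (4aR,5R,6R)-4a,5-dimethyl-6-[(triethylsilyl)oxy]-4,4a,5,6,7,8-hexahydronaphthalen-2(3H)-one | CC[Si](CC)(CC)O[C@@H]1CCC2=CC(=O)CC[C@]2(C)[C@H]1C
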